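**Retrosynthetic overview**

1. Ascomindone B comes from its penta-MOM ether; the five-membered indenone ring is cut at C1–C2 and C2=C3 (phosphonate acylation, then intramolecular Horner–Wadsworth–Emmons) into a ring A–ring B benzylic phosphonate (ring A as carboxylate) and a ring C–ring D 2-aroylbenzoate.
2. The strategy rests on ring B: its aryloxy carbon sits between a C–OH and the carbon bonded to indenone C2, with OMe meta to that OH. This resorcinol monomethyl ether pattern is what a vinylketene plus alkoxyalkyne benzannulation delivers, so ring B is built around the ether instead of being coupled to ring A.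
3. Ring B is cut into a β-aryloxy vinyl diazoketone (ketone C → C–OH, diazo C → CH, α-C → C–CH2O, β-C → C–OAr) and methoxyacetylene (CH and C–OMe). The hindered ether C–O bond is made beforehand at a vinylic carbon, by oxa-Michael addition of the ring A phenol to butynone; the α-CH2O group follows by iodination and Stille coupling.
4. The keto ester comes from a 3-arylphthalide, made from lithiated orcinol bis-MOM ether and a ring C formyl ester (methyl 3,5-dimethoxybenzoate, formylation, chelation-controlled demethylation), then lactone C–H oxygenation.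
5. Ring order: rings A, C and D are bought; ring B is formed in step 8 and the indenone five-membered ring in step 21.

Key step: step 8

Assumption: the target has no stereocentre (axial chirality is taken as not fixed); the enol-ether double bond of 4–9 is drawn with acyl trans to aryloxy, either geometric isomer should serve in step 8, and 14, 16, 30, 31 and 34 are racemic or diastereomer mixtures.

**Route**

Step 1
Reactants: 1 methyl 2,6-dihydroxy-4-methylbenzoate
Product: 2 methyl 2-hydroxy-6-(methoxymethoxy)-4-methylbenzoate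
Conditions: MOMCl (1.05 equiv), i-Pr2NEt, CH2Cl2, 0 °C
Reagents that add atoms: chloromethyl methyl ether, COCCl
Why: Williamson-type O-alkylation (MOM protection) of a symmetric diol, which should stop at the mono-ether because the remaining hydroxyl is then locked in a hydrogen bond to the ester carbonyl.

Step 2
Reactants: 2 methyl 2-hydroxy-6-(methoxymethoxy)-4-methylbenzoate; 3 but-3-yn-2-one
Product: 4 methyl 2-(methoxymethoxy)-4-methyl-6-{[(E)-3-oxobut-1-en-1-yl]oxy}benzoate
Conditions: DABCO (10 mol %), CH2Cl2, 0 °C → rt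
Reagents that add atoms: none
Why: Amine-catalysed oxa-Michael addition of a phenol to an ynone forms the hindered aryl–O bond at an unhindered sp carbon and should give the (E)-β-aryloxy enone under thermodynamic control.

Step 3
Reactants: 4 methyl 2-(methoxymethoxy)-4-methyl-6-{[(E)-3-oxobut-1-en-1-yl]oxy}benzoate
Product: 5 methyl 2-{[(Z)-2-iodo-3-oxobut-1-en-1-yl]oxy}-6-(methoxymethoxy)-4-methylbenzoate
Conditions: I2, pyridine, DMAP (cat.), CH2Cl2, 0 °C → rt
Reagents that add atoms: iodine, II
Why: Johnson-type α-iodination of an enone (amine conjugate addition, iodination of the enolate, elimination) is confined to the α-carbon and should leave the ester-deactivated ring A untouched.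

Step 4
Reactants: 5 methyl 2-{[(Z)-2-iodo-3-oxobut-1-en-1-yl]oxy}-6-(methoxymethoxy)-4-methylbenzoate
Product: 6 methyl 2-{[(E)-2-(hydroxymethyl)-3-oxobut-1-en-1-yl]oxy}-6-(methoxymethoxy)-4-methylbenzoate
Conditions: Bu3SnCH2OH (1.5 equiv), Pd(PPh3)4 (5 mol %), dioxane, 90 °C
Reagents that add atoms: (tributylstannyl)methanol, OC[Sn](CCCC)(CCCC)CCCC
Why: Stille (Kosugi–Migita) coupling of an α-iodoenone transfers the hydroxymethyl group with retention of alkene geometry, so the C1 unit is placed at the α-carbon without the regiochemical and β-elimination problems of formylating a β-silyloxy ketone.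

Step 5
Reactants: 6 methyl 2-{[(E)-2-(hydroxymethyl)-3-oxobut-1-en-1-yl]oxy}-6-(methoxymethoxy)-4-methylbenzoate
Product: 7 methyl 2-{[(E)-2-{[tert-butyl(dimethyl)silyl]oxymethyl}-3-oxobut-1-en-1-yl]oxy}-6-(methoxymethoxy)-4-methylbenzoate
Conditions: TBSCl, imidazole, DMF, rt
Reagents that add atoms: tert-butyldimethylsilyl chloride, CC(C)(C)[Si](C)(C)Cl
Why: Standard silylation of a primary alcohol, needed because a free hydroxyl would consume base in step 6 and trap the ketene in step 8.

Step 6
Reactants: 7 methyl 2-{[(E)-2-{[tert-butyl(dimethyl)silyl]oxymethyl}-3-oxobut-1-en-1-yl]oxy}-6-(methoxymethoxy)-4-methylbenzoate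
Product: 9 methyl 2-{[(E)-2-{[tert-butyl(dimethyl)silyl]oxymethyl}-4-diazo-3-oxobut-1-en-1-yl]oxy}-6-(methoxymethoxy)-4-methylbenzoate, via trifluoroacetyl ketone 8 (not isolated)
Conditions: LiN(SiMe3)2, THF, −78 °C; CF3CO2CH2CF3; 5% HCl work-up; then MsN3, Et3N, H2O (1 equiv), MeCN, rt
Reagents that add atoms: methanesulfonyl azide, CS(=O)(=O)N=[N+]=[N-] (2,2,2-trifluoroethyl trifluoroacetate, O=C(OCC(F)(F)F)C(F)(F)F, supplies the trifluoroacetyl group of 8 only)
Why: Danheiser detrifluoroacetylative diazo transfer (Regitz type): kinetic deprotonation of the only enolisable position (the methyl group), Claisen trifluoroacetylation to activate it, then diazo transfer with retro-Claisen loss of the trifluoroacetyl group.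

Step 7
Reactants: 10 chloroacetaldehyde dimethyl acetal
Product: 12 methoxyacetylene, via sodium methoxyacetylide 11 (not isolated)
Conditions: NaNH2 (3 equiv), liq. NH3, −33 °C; evaporate NH3; sat. aq. NaCl, −70 °C; distil into cold ClCH2CH2Cl
Reagents that add atoms: none
Why: Twofold amide-induced elimination (HCl, then methanol) from an α-chloroacetal gives the sodium alkoxyacetylide, protonated on quench; this is the standard alkoxyacetylene preparation.

Step 8
Reactants: 9 methyl 2-{[(E)-2-{[tert-butyl(dimethyl)silyl]oxymethyl}-4-diazo-3-oxobut-1-en-1-yl]oxy}-6-(methoxymethoxy)-4-methylbenzoate; 12 methoxyacetylene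
Product: 17 methyl 2-[2-{[tert-butyl(dimethyl)silyl]oxymethyl}-6-hydroxy-4-methoxyphenoxy]-6-(methoxymethoxy)-4-methylbenzoate, via vinylketene 13 (not isolated), via vinylcyclobutenone 14 (not isolated), via dienylketene 15 (not isolated), via cyclohexadienone 16 (not isolated)
Conditions: 12 (4 equiv), ClCH2CH2Cl, hν (254 nm, low-pressure Hg lamp, quartz), 20 °C; then sealed tube, 80 °C
Reagents that add atoms: none
Why: Irradiation expels N2 and the alkenyl group migrates in a photo-Wolff rearrangement to the 4-aryloxy vinylketene 13, which adds methoxyacetylene by [2+2] cycloaddition to cyclobutenone 14; reversible 4π ring opening gives dienylketene 15, 6π electrocyclisation gives dienone 16, and enolisation gives the phenol. The closest known reaction type is the Danheiser benzannulation in its photochemical Wolff version with alkoxyacetylenes, which gives resorcinol monoethers; the 4-aryloxy group is a new substituent within that class. Ring B is closed by disrotatory 6π electrocyclisation of the dienylketene (ketene carbon to the aryloxy-bearing vinyl carbon), and three C–C bonds are formed in all: C1–C2 and C3–C4 in the cycloaddition and C1–C6 in the electrocyclisation (ring B numbered from the hydroxyl carbon). No stereocentre is created, since the sp3 centres of 14 and 16 are lost on aromatisation. The step needs the ketene carbonyl carbon to bond to the unsubstituted alkyne carbon, which the polarisation of the alkoxyalkyne (nucleophilic β-carbon) secures and which puts OMe meta to the new OH, while the connectivity of 9 fixes the aryloxy carbon next to the hydroxyl carbon and the CH2OTBS carbon beside it. It also needs the Wolff shift to outrun capture of the acylcarbene by the enol-ether oxygen, for which direct photolysis without a metal carbenoid and an excess of alkyne are chosen.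

Step 9
Reactants: 17 methyl 2-[2-{[tert-butyl(dimethyl)silyl]oxymethyl}-6-hydroxy-4-methoxyphenoxy]-6-(methoxymethoxy)-4-methylbenzoate
Product: 18 methyl 2-[2-{[tert-butyl(dimethyl)silyl]oxymethyl}-4-methoxy-6-(methoxymethoxy)phenoxy]-6-(methoxymethoxy)-4-methylbenzoate
Conditions: MOMCl, i-Pr2NEt, CH2Cl2, 0 °C → rt
Reagents that add atoms: chloromethyl methyl ether, COCCl
Why: MOM protection (Williamson type) keeps the new phenol from consuming base in step 21 and from being methylated in step 22.

Step 10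
Reactants: 18 methyl 2-[2-{[tert-butyl(dimethyl)silyl]oxymethyl}-4-methoxy-6-(methoxymethoxy)phenoxy]-6-(methoxymethoxy)-4-methylbenzoate
Product: 19 methyl 2-[2-(hydroxymethyl)-4-methoxy-6-(methoxymethoxy)phenoxy]-6-(methoxymethoxy)-4-methylbenzoate
Conditions: Bu4NF, THF, 0 °C; aq. NH4Cl
Reagents that add atoms: none
Why: Fluoride-mediated desilylation of a primary TBS ether, to which MOM ethers, the hindered ester and the diaryl ether are inert.

Step 11
Reactants: 19 methyl 2-[2-(hydroxymethyl)-4-methoxy-6-(methoxymethoxy)phenoxy]-6-(methoxymethoxy)-4-methylbenzoate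
Product: 20 methyl 2-[2-(bromomethyl)-4-methoxy-6-(methoxymethoxy)phenoxy]-6-(methoxymethoxy)-4-methylbenzoate
Conditions: CBr4, PPh3, 2,6-lutidine, CH2Cl2, 0 °C
Reagents that add atoms: carbon tetrabromide, BrC(Br)(Br)Br
Why: Appel bromination of a benzylic alcohol (SN2 on the alkoxyphosphonium ion) runs under buffered, near-neutral conditions that MOM ethers tolerate.

Step 12
Reactants: 20 methyl 2-[2-(bromomethyl)-4-methoxy-6-(methoxymethoxy)phenoxy]-6-(methoxymethoxy)-4-methylbenzoate
Product: 21 methyl 2-[2-{[di(propan-2-yloxy)phosphoryl]methyl}-4-methoxy-6-(methoxymethoxy)phenoxy]-6-(methoxymethoxy)-4-methylbenzoate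
Conditions: P(Oi-Pr)3 (neat), 130 °C
Reagents that add atoms: triisopropyl phosphite, CC(C)OP(OC(C)C)OC(C)C
Why: Michaelis–Arbuzov reaction of a reactive benzylic bromide; isopropyl esters are chosen so that the phosphonate survives the hydroxide of step 13.

Step 13
Reactants: 21 methyl 2-[2-{[di(propan-2-yloxy)phosphoryl]methyl}-4-methoxy-6-(methoxymethoxy)phenoxy]-6-(methoxymethoxy)-4-methylbenzoate
Product: 22 2-[2-{[di(propan-2-yloxy)phosphoryl]methyl}-4-methoxy-6-(methoxymethoxy)phenoxy]-6-(methoxymethoxy)-4-methylbenzoic acid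
Conditions: KOH, EtOH–H2O (4:1), 80 °C; then 1 M HCl to pH 3, 0 °C
Reagents that add atoms: potassium hydroxide, [K+].[OH-]
Why: Forcing saponification (BAc2) of the 2,6-dioxygenated benzoate, which MOM ethers and the diisopropyl phosphonate tolerate; the carboxylate later shields ring A from seven-membered Claisen closure by the benzylic anion.

Step 14
Reactants: 23 methyl 3,5-dimethoxybenzoate
Product: 24 methyl 2-formyl-3,5-dimethoxybenzoate
Conditions: Cl2CHOMe, TiCl4, CH2Cl2, −20 → 0 °C; H2O
Reagents that add atoms: dichloromethyl methyl ether, COC(Cl)Cl; water, O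
Why: Rieche formylation (electrophilic aromatic substitution) at C2, which is ortho and para to the two methoxy groups and not flanked by both of them.

Step 15
Reactants: 24 methyl 2-formyl-3,5-dimethoxybenzoate
Product: 25 methyl 2-formyl-3-hydroxy-5-methoxybenzoate
Conditions: BCl3 (1.2 equiv), CH2Cl2, −78 → 0 °C; H2O
Reagents that add atoms: none
Why: Chelation-controlled Lewis acid demethylation: BCl3 bound to the formyl oxygen cleaves only the ortho methoxy group through a six-membered chelate, which differentiates the two ring C oxygens.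

Step 16
Reactants: 25 methyl 2-formyl-3-hydroxy-5-methoxybenzoate
Product: 26 methyl 2-formyl-5-methoxy-3-(methoxymethoxy)benzoate
Conditions: MOMCl, i-Pr2NEt, DMAP (cat.), CH2Cl2, 40 °C
Reagents that add atoms: chloromethyl methyl ether, COCCl
Why: MOM protection (Williamson type) of the chelated phenol, giving the same acid-labile group as on the other rings.

Step 17
Reactants: 27 orcinol (5-methylbenzene-1,3-diol)
Product: 28 1,3-bis(methoxymethoxy)-5-methylbenzene
Conditions: NaH, MOMCl, DMF, 0 °C → rt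
Reagents that add atoms: chloromethyl methyl ether, COCCl
Why: Double Williamson-type MOM protection, which also installs two cooperating directing groups for the lithiation of step 18.

Step 18
Reactants: 28 1,3-bis(methoxymethoxy)-5-methylbenzene; 26 methyl 2-formyl-5-methoxy-3-(methoxymethoxy)benzoate
Product: 31 3-[2,6-bis(methoxymethoxy)-4-methylphenyl]-6-methoxy-4-(methoxymethoxy)-2-benzofuran-1(3H)-one, via aryllithium 29 (not isolated), via lithium alkoxide 30 (not isolated)
Conditions: n-BuLi, THF, 0 °C → rt; then 26, −78 °C → rt; aq. NH4Cl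
Reagents that add atoms: none
Why: Directed ortho-lithiation at C2 between the two OMOM groups, 1,2-addition to the aldehyde (faster than to the ester at −78 °C) and lactonisation of the alkoxide onto the neighbouring ester give the racemic phthalide.

Step 19
Reactants: 31 3-[2,6-bis(methoxymethoxy)-4-methylphenyl]-6-methoxy-4-(methoxymethoxy)-2-benzofuran-1(3H)-one
Product: 32 2-[2,6-bis(methoxymethoxy)-4-methylbenzoyl]-5-methoxy-3-(methoxymethoxy)benzoic acid
Conditions: t-BuOK, O2, P(OEt)3, THF–DMF, −40 → 0 °C; then 1 M HCl to pH 3, 0 °C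
Reagents that add atoms: dioxygen, O=O
Why: Enolate oxygenation: the doubly benzylic lactone C–H is deprotonated, the anion is trapped by O2, the hydroperoxide is reduced by the phosphite, and the lactol opens to the 2-aroylbenzoate.

Step 20
Reactants: 32 2-[2,6-bis(methoxymethoxy)-4-methylbenzoyl]-5-methoxy-3-(methoxymethoxy)benzoic acid
Product: 33 methyl 2-[2,6-bis(methoxymethoxy)-4-methylbenzoyl]-5-methoxy-3-(methoxymethoxy)benzoate
Conditions: MeI, K2CO3, DMF, rt
Reagents that add atoms: iodomethane, CI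
Why: SN2 alkylation on the carboxylate oxygen gives the open keto ester and not the cyclic pseudo-ester.

Step 21
Reactants: 22 2-[2-{[di(propan-2-yloxy)phosphoryl]methyl}-4-methoxy-6-(methoxymethoxy)phenoxy]-6-(methoxymethoxy)-4-methylbenzoic acid; 33 methyl 2-[2,6-bis(methoxymethoxy)-4-methylbenzoyl]-5-methoxy-3-(methoxymethoxy)benzoate
Product: 35 2-{2-[3-[2,6-bis(methoxymethoxy)-4-methylphenyl]-6-methoxy-4-(methoxymethoxy)-1-oxo-1H-inden-2-yl]-4-methoxy-6-(methoxymethoxy)phenoxy}-6-(methoxymethoxy)-4-methylbenzoic acid, via keto phosphonate 34 (not isolated)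
Conditions: NaN(SiMe3)2 (3.3 equiv), THF, −78 °C; then 33, −78 → 20 °C; then 50 °C; 1 M HCl to pH 3, 0 °C
Reagents that add atoms: none
Why: Claisen-type acylation of the phosphonate carbanion by the methyl ester, then intramolecular Horner–Wadsworth–Emmons olefination of the diaryl ketone by the β-keto phosphonate anion (five-membered ring closure, loss of phosphate), forms C1–C2 and C2=C3 of the indenone; the ring A carboxylate and the non-enolisable keto ester leave no competing acidic or electrophilic site.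

Step 22
Reactants: 35 2-{2-[3-[2,6-bis(methoxymethoxy)-4-methylphenyl]-6-methoxy-4-(methoxymethoxy)-1-oxo-1H-inden-2-yl]-4-methoxy-6-(methoxymethoxy)phenoxy}-6-(methoxymethoxy)-4-methylbenzoic acid
Product: 36 methyl 2-{2-[3-[2,6-bis(methoxymethoxy)-4-methylphenyl]-6-methoxy-4-(methoxymethoxy)-1-oxo-1H-inden-2-yl]-4-methoxy-6-(methoxymethoxy)phenoxy}-6-(methoxymethoxy)-4-methylbenzoate
Conditions: MeI, K2CO3, DMF, rt
Reagents that add atoms: iodomethane, CI
Why: Carboxylate SN2 alkylation restores the ring A methyl ester regardless of its steric shielding, while all phenols are still masked.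

Step 23
Reactants: 36 methyl 2-{2-[3-[2,6-bis(methoxymethoxy)-4-methylphenyl]-6-methoxy-4-(methoxymethoxy)-1-oxo-1H-inden-2-yl]-4-methoxy-6-(methoxymethoxy)phenoxy}-6-(methoxymethoxy)-4-methylbenzoate
Product: 37 ascomindone B
Conditions: 3 M HCl (aq), MeOH–THF, 45 °C
Reagents that add atoms: none
Why: Acid-catalysed acetal exchange removes all five MOM groups, with methanol trapping the formaldehyde unit as dimethoxymethane so that the electron-rich rings are not hydroxymethylated; the methyl ethers and the hindered methyl ester should survive.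

**Compound list**

1 | methyl 2,6-dihydroxy-4-methylbenzoate | COC(=O)c1c(O)cc(C)cc1O | starting material
2 | methyl 2-hydroxy-6-(methoxymethoxy)-4-methylbenzoate | COC(=O)c1c(O)cc(C)cc1OCOC | intermediate
3 | but-3-yn-2-one | CC(=O)C#C | starting material
4 | methyl 2-(methoxymethoxy)-4-methyl-6-{[(E)-3-oxobut-1-en-1-yl]oxy}benzoate | CC(=O)/C=C/Oc1cc(C)cc(OCOC)c1C(=O)OC | intermediate
5 | methyl 2-{[(Z)-2-iodo-3-oxobut-1-en-1-yl]oxy}-6-(methoxymethoxy)-4-methylbenzoate | CC(=O)/C(I)=C/Oc1cc(C)cc(OCOC)c1C(=O)OC | intermediate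
6 | methyl 2-{[(E)-2-(hydroxymethyl)-3-oxobut-1-en-1-yl]oxy}-6-(methoxymethoxy)-4-methylbenzoate | CC(=O)/C(CO)=C/Oc1cc(C)cc(OCOC)c1C(=O)OC | intermediate
7 | methyl 2-{[(E)-2-{[tert-butyl(dimethyl)silyl]oxymethyl}-3-oxobut-1-en-1-yl]oxy}-6-(methoxymethoxy)-4-methylbenzoate | CC(=O)/C(CO[Si](C)(C)C(C)(C)C)=C/Oc1cc(C)cc(OCOC)c1C(=O)OC | intermediate
8 | methyl 2-{[(E)-2-{[tert-butyl(dimethyl)silyl]oxymethyl}-6,6,6-trifluoro-3,5-dioxohex-1-en-1-yl]oxy}-6-(methoxymethoxy)-4-methylbenzoate | O=C(CC(=O)C(F)(F)F)/C(CO[Si](C)(C)C(C)(C)C)=C/Oc1cc(C)cc(OCOC)c1C(=O)OC | intermediate (not isolated)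
9 | methyl 2-{[(E)-2-{[tert-butyl(dimethyl)silyl]oxymethyl}-4-diazo-3-oxobut-1-en-1-yl]oxy}-6-(methoxymethoxy)-4-methylbenzoate | [N-]=[N+]=CC(=O)/C(CO[Si](C)(C)C(C)(C)C)=C/Oc1cc(C)cc(OCOC)c1C(=O)OC | intermediate
10 | chloroacetaldehyde dimethyl acetal (2-chloro-1,1-dimethoxyethane) | COC(CCl)OC | starting material
11 | sodium methoxyacetylide | [Na+].[C-]#COC | intermediate (not isolated)
12 | methoxyacetylene | COC#C | intermediate
13 | methyl 2-{[(1Z)-2-{[tert-butyl(dimethyl)silyl]oxymethyl}-4-oxobuta-1,3-dien-1-yl]oxy}-6-(methoxymethoxy)-4-methylbenzoate (4-aryloxy vinylketene) | O=C=C/C(CO[Si](C)(C)C(C)(C)C)=C/Oc1cc(C)cc(OCOC)c1C(=O)OC | intermediate (not isolated)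
14 | methyl 2-{[(1Z)-3-{[tert-butyl(dimethyl)silyl]oxy}-2-(2-methoxy-4-oxocyclobut-2-en-1-yl)prop-1-en-1-yl]oxy}-6-(methoxymethoxy)-4-methylbenzoate (racemic) | O=C1C=C(OC)C1/C(CO[Si](C)(C)C(C)(C)C)=C/Oc1cc(C)cc(OCOC)c1C(=O)OC | intermediate (not isolated)
15 | methyl 2-{[(1Z,3E)-2-{[tert-butyl(dimethyl)silyl]oxymethyl}-4-methoxy-6-oxohexa-1,3,5-trien-1-yl]oxy}-6-(methoxymethoxy)-4-methylbenzoate (dienylketene) | O=C=C/C(OC)=C\C(CO[Si](C)(C)C(C)(C)C)=C\Oc1cc(C)cc(OCOC)c1C(=O)OC | intermediate (not isolated)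
16 | methyl 2-{[2-{[tert-butyl(dimethyl)silyl]oxymethyl}-4-methoxy-6-oxocyclohexa-2,4-dien-1-yl]oxy}-6-(methoxymethoxy)-4-methylbenzoate (racemic) | O=C1C=C(OC)C=C(CO[Si](C)(C)C(C)(C)C)C1Oc1cc(C)cc(OCOC)c1C(=O)OC | intermediate (not isolated)
17 | methyl 2-[2-{[tert-butyl(dimethyl)silyl]oxymethyl}-6-hydroxy-4-methoxyphenoxy]-6-(methoxymethoxy)-4-methylbenzoate | COC(=O)c1c(OCOC)cc(C)cc1Oc1c(O)cc(OC)cc1CO[Si](C)(C)C(C)(C)C | intermediate
18 | methyl 2-[2-{[tert-butyl(dimethyl)silyl]oxymethyl}-4-methoxy-6-(methoxymethoxy)phenoxy]-6-(methoxymethoxy)-4-methylbenzoate | COC(=O)c1c(OCOC)cc(C)cc1Oc1c(OCOC)cc(OC)cc1CO[Si](C)(C)C(C)(C)C | intermediate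
19 | methyl 2-[2-(hydroxymethyl)-4-methoxy-6-(methoxymethoxy)phenoxy]-6-(methoxymethoxy)-4-methylbenzoate | COC(=O)c1c(OCOC)cc(C)cc1Oc1c(OCOC)cc(OC)cc1CO | intermediate
20 | methyl 2-[2-(bromomethyl)-4-methoxy-6-(methoxymethoxy)phenoxy]-6-(methoxymethoxy)-4-methylbenzoate | COC(=O)c1c(OCOC)cc(C)cc1Oc1c(OCOC)cc(OC)cc1CBr | intermediate
21 | methyl 2-[2-{[di(propan-2-yloxy)phosphoryl]methyl}-4-methoxy-6-(methoxymethoxy)phenoxy]-6-(methoxymethoxy)-4-methylbenzoate | COC(=O)c1c(OCOC)cc(C)cc1Oc1c(OCOC)cc(OC)cc1CP(=O)(OC(C)C)OC(C)C | intermediate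
22 | 2-[2-{[di(propan-2-yloxy)phosphoryl]methyl}-4-methoxy-6-(methoxymethoxy)phenoxy]-6-(methoxymethoxy)-4-methylbenzoic acid | OC(=O)c1c(OCOC)cc(C)cc1Oc1c(OCOC)cc(OC)cc1CP(=O)(OC(C)C)OC(C)C | intermediate
23 | methyl 3,5-dimethoxybenzoate | COC(=O)c1cc(OC)cc(OC)c1 | starting material
24 | methyl 2-formyl-3,5-dimethoxybenzoate | COC(=O)c1cc(OC)cc(OC)c1C=O | intermediate
25 | methyl 2-formyl-3-hydroxy-5-methoxybenzoate | COC(=O)c1cc(OC)cc(O)c1C=O | intermediate
26 | methyl 2-formyl-5-methoxy-3-(methoxymethoxy)benzoate | COC(=O)c1cc(OC)cc(OCOC)c1C=O | intermediate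
27 | orcinol (5-methylbenzene-1,3-diol) | Cc1cc(O)cc(O)c1 | starting material
28 | 1,3-bis(methoxymethoxy)-5-methylbenzene | Cc1cc(OCOC)cc(OCOC)c1 | intermediate
29 | [2,6-bis(methoxymethoxy)-4-methylphenyl]lithium | [Li]c1c(OCOC)cc(C)cc1OCOC | intermediate (not isolated)
30 | lithium alkoxide of methyl 2-{[2,6-bis(methoxymethoxy)-4-methylphenyl](hydroxy)methyl}-5-methoxy-3-(methoxymethoxy)benzoate (racemic) | COC(=O)c1cc(OC)cc(OCOC)c1C([O-])c1c(OCOC)cc(C)cc1OCOC.[Li+] | intermediate (not isolated)
31 | 3-[2,6-bis(methoxymethoxy)-4-methylphenyl]-6-methoxy-4-(methoxymethoxy)-2-benzofuran-1(3H)-one (racemic) | O=C1OC(c2c(OCOC)cc(C)cc2OCOC)c2c(OCOC)cc(OC)cc21 | intermediate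
32 | 2-[2,6-bis(methoxymethoxy)-4-methylbenzoyl]-5-methoxy-3-(methoxymethoxy)benzoic acid | OC(=O)c1cc(OC)cc(OCOC)c1C(=O)c1c(OCOC)cc(C)cc1OCOC | intermediate
33 | methyl 2-[2,6-bis(methoxymethoxy)-4-methylbenzoyl]-5-methoxy-3-(methoxymethoxy)benzoate | COC(=O)c1cc(OC)cc(OCOC)c1C(=O)c1c(OCOC)cc(C)cc1OCOC | intermediate
34 | 2-[2-{2-[2-[2,6-bis(methoxymethoxy)-4-methylbenzoyl]-5-methoxy-3-(methoxymethoxy)phenyl]-1-[di(propan-2-yloxy)phosphoryl]-2-oxoethyl}-4-methoxy-6-(methoxymethoxy)phenoxy]-6-(methoxymethoxy)-4-methylbenzoic acid (racemic; present as its sodium salt) | OC(=O)c1c(OCOC)cc(C)cc1Oc1c(OCOC)cc(OC)cc1C(P(=O)(OC(C)C)OC(C)C)C(=O)c1cc(OC)cc(OCOC)c1C(=O)c1c(OCOC)cc(C)cc1OCOC | intermediate (not isolated)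
35 | 2-{2-[3-[2,6-bis(methoxymethoxy)-4-methylphenyl]-6-methoxy-4-(methoxymethoxy)-1-oxo-1H-inden-2-yl]-4-methoxy-6-(methoxymethoxy)phenoxy}-6-(methoxymethoxy)-4-methylbenzoic acid | OC(=O)c1c(OCOC)cc(C)cc1Oc1c(OCOC)cc(OC)cc1C1=C(c2c(OCOC)cc(C)cc2OCOC)c2c(OCOC)cc(OC)cc2C1=O | intermediate
36 | methyl 2-{2-[3-[2,6-bis(methoxymethoxy)-4-methylphenyl]-6-methoxy-4-(methoxymethoxy)-1-oxo-1H-inden-2-yl]-4-methoxy-6-(methoxymethoxy)phenoxy}-6-(methoxymethoxy)-4-methylbenzoate | COC(=O)c1c(OCOC)cc(C)cc1Oc1c(OCOC)cc(OC)cc1C1=C(c2c(OCOC)cc(C)cc2OCOC)c2c(OCOC)cc(OC)cc2C1=O | intermediate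
37 | ascomindone B | COC(=O)c1c(O)cc(C)cc1Oc1c(O)cc(OC)cc1C1=C(c2c(O)cc(C)cc2O)c2c(O)cc(OC)cc2C1=O | target

**Step count and risks**

Total steps: 23. Longest linear sequence: 15 steps (steps 1–6, 8–13, 21–23).

Steps most likely to fail:

1. Step 8 (key benzannulation). The photogenerated acylcarbene may be captured by the neighbouring enol-ether oxygen before the Wolff shift, the aryloxy enone chromophore may photodegrade, the ketene may acylate the product phenol, or the cyclobutenone may stall before ring opening. Fallback: give up the benzannulation and form the diaryl ether by copper-mediated coupling, setting out from phenol 2 and rejoining at alcohol 19. Commercial 3-hydroxy-5-methoxybenzaldehyde is MOM-protected to 3-methoxy-5-(methoxymethoxy)benzaldehyde F1. This is brominated between the formyl and OMOM groups by α-amino alkoxide-directed ortho-lithiation (LiN(Me)CH2CH2NMe2, n-BuLi, then BrCCl2CCl2Br) to 2-bromo-5-methoxy-3-(methoxymethoxy)benzaldehyde F2. Ullmann etherification of 2 with F2 (CuI, N,N-dimethylglycine, Cs2CO3, dioxane, 105 °C; the ortho-formyl group activates the bromide) should give methyl 2-[2-formyl-4-methoxy-6-(methoxymethoxy)phenoxy]-6-(methoxymethoxy)-4-methylbenzoate F3. NaBH4 in MeOH at 0 °C reduces F3 to 19, and the route resumes at step 11.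

2. Step 21 (acylation/olefination). The carbanion may add to the diaryl ketone and lactonise to a 3,3-disubstituted phthalide instead of attacking the ester, or the closure may stall at the keto phosphonate because the ketone is flanked by three ortho substituents. Fallback: separate the two events, setting out from acid 22 and phthalide 31 and rejoining at 35. The dianion of 22 (NaN(SiMe3)2, 2.2 equiv, THF, −78 °C) is acylated by lactone 31, in which no ketone competes, to give the hydroxy keto phosphonate 2-[2-{2-[2-{[2,6-bis(methoxymethoxy)-4-methylphenyl](hydroxy)methyl}-5-methoxy-3-(methoxymethoxy)phenyl]-1-[di(propan-2-yloxy)phosphoryl]-2-oxoethyl}-4-methoxy-6-(methoxymethoxy)phenoxy]-6-(methoxymethoxy)-4-methylbenzoic acid F4. Dess–Martin oxidation of the diaryl carbinol gives 34 as an isolated compound. Ring closure under potassium conditions (K2CO3, 18-crown-6, toluene, 80 °C) should give 35, and the route resumes at step 22.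

3. Step 4 (Stille hydroxymethylation). Transfer of the sp3 hydroxymethyl group may be slow, so that butyl transfer, protodeiodination or loss of the aryloxy group takes over. Fallback: attach ring A to a preformed four-carbon unit by addition–elimination, setting out from phenol 2 and rejoining at 7, so that steps 2 to 5 are bypassed. The Morita–Baylis–Hillman adduct of methyl vinyl ketone and formaldehyde (DABCO), 3-(hydroxymethyl)but-3-en-2-one F5, is silylated (TBSCl, imidazole) to 3-{[tert-butyl(dimethyl)silyl]oxymethyl}but-3-en-2-one F6. Bromination (Br2, CH2Cl2, −78 °C) gives 3,4-dibromo-3-{[tert-butyl(dimethyl)silyl]oxymethyl}butan-2-one F7, and dehydrobromination (Et3N) gives 4-bromo-3-{[tert-butyl(dimethyl)silyl]oxymethyl}but-3-en-2-one F8. The caesium phenoxide of 2 (Cs2CO3, MeCN, rt) displaces the vinylic bromide to give 7.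

Further compounds

F1 | step 8 | 3-methoxy-5-(methoxymethoxy)benzaldehyde | COCOc1cc(OC)cc(C=O)c1
F2 | step 8 | 2-bromo-5-methoxy-3-(methoxymethoxy)benzaldehyde | COCOc1cc(OC)cc(C=O)c1Br
F3 | step 8 | methyl 2-[2-formyl-4-methoxy-6-(methoxymethoxy)phenoxy]-6-(methoxymethoxy)-4-methylbenzoate | COC(=O)c1c(OCOC)cc(C)cc1Oc1c(OCOC)cc(OC)cc1C=O
F4 | step 21 | 2-[2-{2-[2-{[2,6-bis(methoxymethoxy)-4-methylphenyl](hydroxy)methyl}-5-methoxy-3-(methoxymethoxy)phenyl]-1-[di(propan-2-yloxy)phosphoryl]-2-oxoethyl}-4-methoxy-6-(methoxymethoxy)phenoxy]-6-(methoxymethoxy)-4-methylbenzoic acid (diastereomer mixture) | OC(=O)c1c(OCOC)cc(C)cc1Oc1c(OCOC)cc(OC)cc1C(P(=O)(OC(C)C)OC(C)C)C(=O)c1cc(OC)cc(OCOC)c1C(O)c1c(OCOC)cc(C)cc1OCOC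
F5 | step 4 | 3-(hydroxymethyl)but-3-en-2-one | CC(=O)C(=C)CO
F6 | step 4 | 3-{[tert-butyl(dimethyl)silyl]oxymethyl}but-3-en-2-one | CC(=O)C(=C)CO[Si](C)(C)C(C)(C)C
F7 | step 4 | 3,4-dibromo-3-{[tert-butyl(dimethyl)silyl]oxymethyl}butan-2-one (racemic) | CC(=O)C(Br)(CBr)CO[Si](C)(C)C(C)(C)C
F8 | step 4 | 4-bromo-3-{[tert-butyl(dimethyl)silyl]oxymethyl}but-3-en-2-one (alkene geometry not fixed) | CC(=O)C(CO[Si](C)(C)C(C)(C)C)=CBr
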